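**Plan**
- Retrosynthesis: the C21 acetate, the C2 hydroxyl and a helper carbonyl at C7 are adjusted last; C6–C12 and C8–C9 are then cut together; next the C2=C18 bridge alkene (metathesis) and the two imide N–C bonds; then C8–C13 (Michael) and C5–C4 (conjugate addition) back to a cyclopentenone; the iodocyclopentenyl acrylate comes from 2-iodocyclopentenone by Claisen rearrangement.
- Forward ring order: cyclopentene (given) → cyclopentanone template → glutarimide → nine-membered N–C5 bridge → cyclopentane and cycloheptene together (key step) → lactam.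
- Enabling feature: C8 and C6 are the two enolisable α-carbons of the imide C1(=O)–N–C7(=O), held 1,3 across quaternary C5. C9 (alkenyl iodide) and C12 (alkyl chloride) are the 1,4-termini of the C9=C10–C11–C12 strap on the cyclopentene. The N–C5 bridge blocks one face of the imide ring.
- Stereochemistry: C15 from asymmetric allylboration plus Claisen chirality transfer; C5 from catalytic asymmetric conjugate addition; C2/C18 from reagent-controlled syn-hydroboration of the Z-alkene; C8 and C6 from the substrate in the key step; C14 from kinetic protonation.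

Key step: step 15

Atom labels used in the text only: C1 lactam C=O; C2 carbinol CH; C3, C4 the CH2 groups between C2 and C5; C5 quaternary carbon bearing C21H2O; C6 ring CH next to C7H2N; C8 quaternary carbon between C1 and C5; C9=C10 the alkene (C9 on C8); C11, C12 the CH2CH2 from C10 to C6; C13 the CH2 on C8; C14 CH(CO2Me); C15 the CH joining C14, C9 and C16; C16, C17 cyclopentene CH2 groups; C18 CH(CH3); C19 NCH2 next to C18.

Assumption: 1, 10 and allyldiisopropoxyborane are taken as purchasable; 13–26 are carried as epimer mixtures at C8 and/or C14, which converge in steps 15 and 17.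

**Route**

Step 1
Reactants: 1 2-iodocyclopent-2-en-1-one
Product: 2 (1S)-2-iodo-1-(prop-2-enyl)cyclopent-2-en-1-ol
Conditions: CH2=CHCH2B(OiPr)2, (S)-3,3′-Br2-BINOL (15 mol %), toluene/PhCF3, −35 °C
Reagents that add atoms: allyldiisopropoxyborane, C=CCB(OC(C)C)OC(C)C
Why: Chiral-diol-catalysed asymmetric allylboration of a ketone should add allyl 1,2 to the α-iodo enone on one enantioface (the catalyst antipode is the one that gives the S carbinol), creating the C–O stereocentre that is relayed to C15.

Step 2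
Reactants: 2 (1S)-2-iodo-1-(prop-2-enyl)cyclopent-2-en-1-ol
Product: 3 methyl [(1R)-2-iodo-3-(prop-2-enyl)cyclopent-2-en-1-yl]acetate
Conditions: MeC(OMe)3, EtCO2H (cat.), xylene, 140 °C, MeOH distilled off
Reagents that add atoms: trimethyl orthoacetate, CC(OC)(OC)OC
Why: Johnson–Claisen rearrangement: the ketene acetal of the tertiary allylic alcohol shifts suprafacially, so C15–C14 forms on the face that carried oxygen (R at C15) and the tetrasubstituted iodoalkene C9=C10 is generated in place.

Step 3
Reactants: 3 methyl [(1R)-2-iodo-3-(prop-2-enyl)cyclopent-2-en-1-yl]acetate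
Product: 6 methyl 2-[(1R)-2-iodo-3-(prop-2-enyl)cyclopent-2-en-1-yl]prop-2-enoate, via Mannich base 4 (not isolated), via methiodide 5 (not isolated)
Conditions: LiN(iPr)2, THF, −78 °C; CH2=NMe2+ I−, −78 → 0 °C; MeI, MeOH, 25 °C; aq. NaHCO3, CH2Cl2
Reagents that add atoms: N,N-dimethylmethyleneiminium iodide (Eschenmoser's salt), C=[N+](C)C.[I-]
Why: Ester enolate Mannich reaction followed by quaternisation and E1cB elimination is the standard α-methylenation of esters and does not touch the ring stereocentre.

Step 4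
Reactants: 6 methyl 2-[(1R)-2-iodo-3-(prop-2-enyl)cyclopent-2-en-1-yl]prop-2-enoate
Product: 8 methyl 2-[(1R)-3-(2-hydroxyethyl)-2-iodocyclopent-2-en-1-yl]prop-2-enoate, via aldehyde 7 (not isolated)
Conditions: OsO4 (2 mol %), NaIO4, 2,6-lutidine, dioxane/H2O, 25 °C; then NaBH4, MeOH, −20 °C
Reagents that add atoms: sodium periodate (oxygen delivered through catalytic OsO4), [Na+].[O-]I(=O)(=O)=O
Why: Lemieux–Johnson cleavage should take the monosubstituted terminal alkene much faster than the electron-poor acrylate or the hindered iodoalkene, and borohydride reduces the aldehyde at low temperature without touching the ester.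

Step 5
Reactants: 8 methyl 2-[(1R)-3-(2-hydroxyethyl)-2-iodocyclopent-2-en-1-yl]prop-2-enoate
Product: 9 methyl 2-[(1R)-3-(2-chloroethyl)-2-iodocyclopent-2-en-1-yl]prop-2-enoate
Conditions: PPh3, N-chlorosuccinimide, CH2Cl2, 0 °C
Reagents that add atoms: N-chlorosuccinimide, O=C1CCC(=O)N1Cl
Why: Appel-type chlorination converts the primary alcohol into the chloride by SN2 displacement of the alkoxyphosphonium under neutral conditions.

Step 6
Reactants: 10 3-(hydroxymethyl)cyclopent-2-en-1-one
Product: 11 3-{[tert-butyl(dimethyl)silyl]oxymethyl}cyclopent-2-en-1-one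
Conditions: t-BuMe2SiCl, imidazole, DMF, 25 °C
Reagents that add atoms: tert-butyldimethylsilyl chloride, CC(C)(C)[Si](C)(C)Cl
Why: Standard silylation of a primary alcohol protects the future C21 oxygen.

Step 7
Reactants: 11 3-{[tert-butyl(dimethyl)silyl]oxymethyl}cyclopent-2-en-1-one
Product: 12 {[(3R)-3-(but-3-enyl)-3-{[tert-butyl(dimethyl)silyl]oxymethyl}cyclopent-1-en-1-yl]oxy}trimethylsilane
Conditions: CH2=CHCH2CH2MgBr, Cu(OTf)2 (3 mol %), chiral imidazolinium salt (NHC precursor, 4 mol %), Et2O, −30 °C; then Me3SiCl, Et3N, 0 °C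
Reagents that add atoms: but-3-enylmagnesium bromide, C=CCC[Mg]Br; chlorotrimethylsilane, C[Si](C)(C)Cl
Why: Copper-catalysed asymmetric conjugate addition of a Grignard reagent to a β-substituted cyclopentenone creates quaternary C5 under ligand control (antipode chosen for 5R), and silylation of the magnesium enolate fixes the enol ether on the C8 side.

Step 8
Reactants: 12 silyl enol ether; 9 methyl 2-[(1R)-3-(2-chloroethyl)-2-iodocyclopent-2-en-1-yl]prop-2-enoate
Product: 13 methyl 3-[(2R)-2-(but-3-enyl)-2-{[tert-butyl(dimethyl)silyl]oxymethyl}-5-oxocyclopentyl]-2-[(1R)-3-(2-chloroethyl)-2-iodocyclopent-2-en-1-yl]propanoate (epimers at C8 and C14)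
Conditions: TiCl4, CH2Cl2, −78 °C; aq. NaHCO3
Reagents that add atoms: none
Why: Mukaiyama–Michael addition of the regiodefined silyl enol ether to the acrylate forms C8–C13 only at C8; the two new CH centres form unselectively, which is harmless because C8 is re-enolised in step 15 and C14 is reset in step 17.

Step 9
Reactants: 13 keto ester
Product: 14 trimethylsilyl enol ether of 13 on the C7 side (C1(OSiMe3)=C7H)
Conditions: LiN(SiMe3)2, Me3SiCl (in situ), THF, −78 °C
Reagents that add atoms: chlorotrimethylsilane, C[Si](C)(C)Cl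
Why: Kinetic enolisation with in situ silylation should remove a proton from the unhindered C7 methylene and not from the tertiary C8–H next to the quaternary centre (regioselective silyl enol ether formation).

Step 10
Reactants: 14 silyl enol ether
Product: 16 diacid (C1 and C7 both CO2H; 3,3-disubstituted glutaric acid carrying the C8 side chain), via aldehyde acid 15 (not isolated)
Conditions: O3, CH2Cl2/MeOH, −78 °C (Sudan red indicator); Me2S; then NaClO2, NaH2PO4, 2-methylbut-2-ene, t-BuOH/H2O, 0 °C
Reagents that add atoms: ozone, [O-][O+]=O; sodium chlorite, [Na+].[O-]Cl=O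
Why: Ozonolysis titrated to an indicator end point should cleave the electron-rich silyl enol ether before the other alkenes, giving C1 acid and C7 aldehyde, and Pinnick oxidation takes the aldehyde to the acid.

Step 11
Reactants: 16 diacid
Product: 19 N-(2-methylprop-2-enyl)glutarimide (C5 bearing but-3-enyl and CH2OTBS, C8 bearing the side chain), via anhydride 17 (not isolated), via amic acid 18 (not isolated)
Conditions: Ac2O, 80 °C; evaporate; CH2=C(CH3)CH2NH2, Et3N, CH2Cl2, 25 °C; then Ac2O, NaOAc, 80 °C
Reagents that add atoms: 2-methylprop-2-en-1-amine, C=C(C)CN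
Why: Cyclic anhydride formation, opening by the primary amine and anhydride-mediated closure is the classical glutarimide synthesis; both amic acid regioisomers converge on the same imide.

Step 12
Reactants: 19 N-methallyl glutarimide
Product: 20 bridged imide with the nine-membered N–C19–C18(CH3)=C2–C3–C4–C5 bridge (Z alkene)
Conditions: second-generation Grubbs catalyst (10 mol %), toluene (2 mM), 80 °C
Reagents that add atoms: none
Why: Ring-closing metathesis between the butenyl group on C5 and the 1,1-disubstituted methallyl group on nitrogen should close the bridge as the ring-constrained Z trisubstituted alkene, helped by the geminal substitution at C5.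

Step 13
Reactants: 20 bridged imide
Product: 21 bridged imide alcohol (2R,18R)
Conditions: IpcBH2 (from (−)-α-pinene), THF, −25 °C; then 30% H2O2, pH 7 phosphate buffer, 0 °C
Reagents that add atoms: hydrogen peroxide, OO
Why: Brown asymmetric hydroboration–oxidation: boron adds to C2 and H to C18 syn, which on the Z alkene fixes the C2–OH/C18–CH3 relationship stereospecifically, and the isopinocampheyl group should select the face giving 2R,18R by analogy with 1-methylcycloalkenes.

Step 14
Reactants: 21 bridged imide alcohol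
Product: 22 bridged imide, C2 tert-butyldiphenylsilyl ether
Conditions: t-BuPh2SiCl, imidazole, DMAP (cat.), DMF, 50 °C
Reagents that add atoms: tert-butyl(chloro)diphenylsilane, CC(C)(C)[Si](Cl)(c1ccccc1)c1ccccc1
Why: Silylation gives a secondary silyl ether that survives base and can later be told apart from the primary TBS ether.

Step 15
Reactants: 22 bridged imide
Product: 24 pentacyclic imide (C8–C9 and C6–C12 formed; 6S,8R), via chloro imide 23 (not isolated)
Conditions: LiN(SiMe3)2 (2.5 equiv), Pd2(dba)3 (5 mol %), P(t-Bu)3 (12 mol %), THF/toluene, 0 → 25 °C; then DMPU, 65 °C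
Reagents that add atoms: none
Why: The amide base enolises the imide, zerovalent palladium inserts into C9–I, the C8 enolate displaces iodide on palladium and reductive elimination forges C8–C9 (23); the second equivalent of base then enolises C6, which displaces the C12 chloride by SN2 to close C6–C12. The closest known reaction types are the palladium-catalysed intramolecular α-alkenylation of amide and ketone enolates with alkenyl halides and the α,α′-annulation of cyclic carbonyl compounds by bis-electrophiles. The cyclopentane closes by reductive elimination from a six-membered palladacycle (5-exo), and the cycloheptene closes by a 7-exo-tet alkylation. Quaternary C8 and the C6 methine are set by the substrate: the N–C5 bridge covers one face of the boat-shaped glutarimide, so both bonds form on the opposite face, and the four-carbon strap can only span C8 and C6 cis. The step needs C8 to couple before C6 (only the C8 enolate reaches palladium through a six-membered palladacycle), palladium to choose the alkenyl iodide over the alkyl chloride, C- over O-alkylation (seven- against nine-membered ring), and imide over ester enolisation (a silylamide base too weak to form the C14 ester enolate, which could otherwise attack C12).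

Step 16
Reactants: 24 pentacyclic imide
Product: 26 pentacyclic lactam (C7 now CH2; epimers at C14), via hydroxy lactam 25 (not isolated)
Conditions: NaBH4, MeOH/CH2Cl2, −20 °C; then Et3SiH, BF3·OEt2, CH2Cl2, −78 → −20 °C
Reagents that add atoms: none
Why: Speckamp-type regioselective imide reduction: borohydride should attack the C7 carbonyl (next to tertiary C6) and not C1 (next to quaternary C8), and ionic hydrogenation of the derived N-acyliminium ion removes the helper oxygen.

Step 17
Reactants: 26 pentacyclic lactam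
Product: 27 pentacyclic lactam, 14R
Conditions: LiN(iPr)2 (1.2 equiv), THF, −78 °C; then AcOH, −78 °C
Reagents that add atoms: none
Why: Deprotonation of the only acidic C–H (C14; the lactam has no α-hydrogen) and kinetic protonation of the ester enolate from the convex face of the diquinane, away from the C5 side and the cyclopentene ring, should put H14 cis to H15 and converge both epimers.

Step 18
Reactants: 27 pentacyclic lactam
Product: 28 C21 primary alcohol (C2 still a TBDPS ether)
Conditions: HF·pyridine, pyridine/THF, 0 → 25 °C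
Reagents that add atoms: none
Why: Fluoride desilylation under buffered acidic conditions removes a primary TBS ether much faster than a hindered secondary TBDPS ether (standard silyl ether orthogonality).

Step 19
Reactants: 28 C21 alcohol
Product: 29 C21 acetate, C2 TBDPS ether
Conditions: Ac2O, pyridine, DMAP (cat.), CH2Cl2, 25 °C
Reagents that add atoms: acetic anhydride, CC(=O)OC(C)=O
Why: DMAP-catalysed acylation of the only free hydroxyl installs the acetate.

Step 20
Reactants: 29 acetate
Product: 30 CNP0296366.1 (2R,5R,6S,8R,14R,15R,18R in the labels above)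
Conditions: Bu4NF, AcOH, THF, 25 °C
Reagents that add atoms: none
Why: Fluoride-mediated desilylation buffered with acetic acid frees the C2 hydroxyl without acetate migration or epimerisation at C14.

**Compound list**

1 | 2-iodocyclopent-2-en-1-one | O=C1CCC=C1I | starting material
2 | (1S)-2-iodo-1-(prop-2-enyl)cyclopent-2-en-1-ol | C=CC[C@@]1(O)CCC=C1I | intermediate
3 | methyl [(1R)-2-iodo-3-(prop-2-enyl)cyclopent-2-en-1-yl]acetate | COC(=O)C[C@H]1CCC(CC=C)=C1I | intermediate
4 | Mannich base, methyl 3-(dimethylamino)-2-[(1R)-2-iodo-3-(prop-2-enyl)cyclopent-2-en-1-yl]propanoate | COC(=O)C(CN(C)C)[C@H]1CCC(CC=C)=C1I | intermediate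
5 | trimethylammonium iodide of 4 | COC(=O)C(C[N+](C)(C)C)[C@H]1CCC(CC=C)=C1I.[I-] | intermediate
6 | methyl 2-[(1R)-2-iodo-3-(prop-2-enyl)cyclopent-2-en-1-yl]prop-2-enoate | COC(=O)C(=C)[C@H]1CCC(CC=C)=C1I | intermediate
7 | methyl 2-[(1R)-2-iodo-3-(2-oxoethyl)cyclopent-2-en-1-yl]prop-2-enoate | COC(=O)C(=C)[C@H]1CCC(CC=O)=C1I | intermediate
8 | methyl 2-[(1R)-3-(2-hydroxyethyl)-2-iodocyclopent-2-en-1-yl]prop-2-enoate | COC(=O)C(=C)[C@H]1CCC(CCO)=C1I | intermediate
9 | methyl 2-[(1R)-3-(2-chloroethyl)-2-iodocyclopent-2-en-1-yl]prop-2-enoate | COC(=O)C(=C)[C@H]1CCC(CCCl)=C1I | intermediate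
10 | 3-(hydroxymethyl)cyclopent-2-en-1-one | O=C1C=C(CO)CC1 | starting material
11 | 3-{[tert-butyl(dimethyl)silyl]oxymethyl}cyclopent-2-en-1-one | O=C1C=C(CO[Si](C)(C)C(C)(C)C)CC1 | intermediate
12 | {[(3R)-3-(but-3-enyl)-3-(TBS-oxymethyl)cyclopent-1-en-1-yl]oxy}trimethylsilane | C[Si](C)(C)OC1=C[C@@](CO[Si](C)(C)C(C)(C)C)(CCC=C)CC1 | intermediate
13 | keto ester from the Michael union (5R,15R; epimers at C8, C14) | COC(=O)C(CC1C(=O)CC[C@]1(CO[Si](C)(C)C(C)(C)C)CCC=C)[C@H]1CCC(CCCl)=C1I | intermediate
14 | trimethylsilyl enol ether of 13, C1(OSiMe3)=C7 | COC(=O)C(CC1C(O[Si](C)(C)C)=CC[C@]1(CO[Si](C)(C)C(C)(C)C)CCC=C)[C@H]1CCC(CCCl)=C1I | intermediate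
15 | aldehyde acid (C1 CO2H, C7 CHO) | COC(=O)C(CC(C(=O)O)[C@@](CC=O)(CO[Si](C)(C)C(C)(C)C)CCC=C)[C@H]1CCC(CCCl)=C1I | intermediate
16 | diacid (C1 and C7 CO2H) | COC(=O)C(CC(C(=O)O)[C@@](CC(=O)O)(CO[Si](C)(C)C(C)(C)C)CCC=C)[C@H]1CCC(CCCl)=C1I | intermediate
17 | glutaric anhydride of 16 | COC(=O)C(CC1C(=O)OC(=O)C[C@]1(CO[Si](C)(C)C(C)(C)C)CCC=C)[C@H]1CCC(CCCl)=C1I | intermediate
18 | amic acid (N-methallyl amide at C7, acid at C1; one regioisomer shown) | COC(=O)C(CC(C(=O)O)[C@@](CC(=O)NCC(C)=C)(CO[Si](C)(C)C(C)(C)C)CCC=C)[C@H]1CCC(CCCl)=C1I | intermediate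
19 | N-(2-methylprop-2-enyl)glutarimide | COC(=O)C(CC1C(=O)N(CC(C)=C)C(=O)C[C@]1(CO[Si](C)(C)C(C)(C)C)CCC=C)[C@H]1CCC(CCCl)=C1I | intermediate
20 | bridged imide, Z-C2=C18 in the nine-membered N–C5 bridge | COC(=O)C(CC1C(=O)N2C/C(C)=C\CC[C@@]1(CO[Si](C)(C)C(C)(C)C)CC2=O)[C@H]1CCC(CCCl)=C1I | intermediate
21 | bridged imide alcohol (2R,18R) | COC(=O)C(CC1C(=O)N2C[C@@H](C)[C@H](O)CC[C@@]1(CO[Si](C)(C)C(C)(C)C)CC2=O)[C@H]1CCC(CCCl)=C1I | intermediate
22 | bridged imide, C2 TBDPS ether | COC(=O)C(CC1C(=O)N2C[C@@H](C)[C@H](O[Si](c3ccccc3)(c4ccccc4)C(C)(C)C)CC[C@@]1(CO[Si](C)(C)C(C)(C)C)CC2=O)[C@H]1CCC(CCCl)=C1I | intermediate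
23 | chloro imide after the first closure (C8–C9 formed, C12–Cl intact) | COC(=O)C1C[C@@]2(C(=O)N3C(=O)C[C@]2(CO[Si](C)(C)C(C)(C)C)CC[C@@H](O[Si](c4ccccc4)(c5ccccc5)C(C)(C)C)[C@H](C)C3)C6=C(CCCl)CC[C@H]16 | intermediate
24 | pentacyclic imide (C7=O retained) | COC(=O)C1C[C@@]23C(=O)N4C(=O)[C@@H](CCC5=C2[C@@H]1CC5)[C@]3(CO[Si](C)(C)C(C)(C)C)CC[C@@H](O[Si](c6ccccc6)(c7ccccc7)C(C)(C)C)[C@H](C)C4 | intermediate
25 | C7 hydroxy lactam | COC(=O)C1C[C@@]23C(=O)N4C(O)[C@@H](CCC5=C2[C@@H]1CC5)[C@]3(CO[Si](C)(C)C(C)(C)C)CC[C@@H](O[Si](c6ccccc6)(c7ccccc7)C(C)(C)C)[C@H](C)C4 | intermediate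
26 | pentacyclic lactam (epimers at C14) | COC(=O)C1C[C@@]23C(=O)N4C[C@@H](CCC5=C2[C@@H]1CC5)[C@]3(CO[Si](C)(C)C(C)(C)C)CC[C@@H](O[Si](c6ccccc6)(c7ccccc7)C(C)(C)C)[C@H](C)C4 | intermediate
27 | pentacyclic lactam, 14R | COC(=O)[C@@H]1C[C@@]23C(=O)N4C[C@@H](CCC5=C2[C@@H]1CC5)[C@]3(CO[Si](C)(C)C(C)(C)C)CC[C@@H](O[Si](c6ccccc6)(c7ccccc7)C(C)(C)C)[C@H](C)C4 | intermediate
28 | C21 alcohol, C2 TBDPS ether | COC(=O)[C@@H]1C[C@@]23C(=O)N4C[C@@H](CCC5=C2[C@@H]1CC5)[C@]3(CO)CC[C@@H](O[Si](c6ccccc6)(c7ccccc7)C(C)(C)C)[C@H](C)C4 | intermediate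
29 | C21 acetate, C2 TBDPS ether | COC(=O)[C@@H]1C[C@@]23C(=O)N4C[C@@H](CCC5=C2[C@@H]1CC5)[C@]3(COC(C)=O)CC[C@@H](O[Si](c6ccccc6)(c7ccccc7)C(C)(C)C)[C@H](C)C4 | intermediate
30 | CNP0296366.1 | COC(=O)[C@@H]1C[C@@]23C(=O)N4C[C@@H](CCC5=C2[C@@H]1CC5)[C@]3(COC(C)=O)CC[C@@H](O)[C@H](C)C4 | target

**Totals and risks**

Total: 20 steps. Longest linear sequence: 18 steps (steps 1–5, then 8–20).

Step 15. The two enolate reactions may interfere: coupling through the C6 enolate, E2 loss of HCl from the chloroethyl arm, proto-deiodination, or a slow reductive elimination at the crowded C8. The fallback makes the two bonds one after the other by different chemistry, setting out from 22. NaBH4 reduction of the C7 carbonyl and dehydration (MsCl, Et3N) give the ene-lactam F1, in which C8–H is the only enolisable position. Palladium-catalysed α-alkenylation (LiN(SiMe3)2, Pd2(dba)3, P(t-Bu)3), which can now be forced, closes C8–C9 to the chloride F2. Finkelstein exchange (NaI, acetone) gives the iodide F3. Bu3SnH/AIBN then generates the C12 radical, which cyclises 7-exo onto the enamide C6=C7 and is reduced at C7, returning to the route at 26.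

Step 13. The borane may add to the wrong face of the bridge alkene, or the metathesis of step 12 may deliver the wrong alkene geometry, either of which gives the wrong C2/C18 pair. The fallback sets both centres before the ring is closed and also avoids step 12; it sets out from 16. Ac2O, then NH3, then Ac2O/NaOAc give the N–H glutarimide F4. Lemieux–Johnson cleavage of the butenyl group gives the aldehyde F5. An Evans syn-aldol with the dibutylboron enolate of (S)-4-benzyl-3-propionyloxazolidin-2-one gives the adduct F6. Silylation (t-BuPh2SiCl) gives the ether F7, and reductive removal of the auxiliary (NaBH4, THF/H2O) gives the primary alcohol F8. Intramolecular Mitsunobu N-alkylation of the imide (PPh3, DIAD, high dilution) closes the bridge and returns to the route at 22.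

Step 10. Ozone may also attack the butenyl group or the iodoalkene. The fallback sets out from 14: Rubottom oxidation (mCPBA, NaHCO3, then mild acid) gives the α-hydroxy ketone F9, which NaIO4 cleaves to the aldehyde acid 15, where it rejoins the route before the Pinnick oxidation.

Further compounds
F1 | step 15 | ene-lactam (C6=C7 enamide, C1 lactam) from 22 | COC(=O)C(CC1C(=O)N2C[C@@H](C)[C@H](O[Si](c3ccccc3)(c4ccccc4)C(C)(C)C)CC[C@@]1(CO[Si](C)(C)C(C)(C)C)C=C2)[C@H]1CCC(CCCl)=C1I
F2 | step 15 | C8–C9 cyclised ene-lactam chloride | COC(=O)C1C[C@@]2(C(=O)N3C=C[C@]2(CO[Si](C)(C)C(C)(C)C)CC[C@@H](O[Si](c4ccccc4)(c5ccccc5)C(C)(C)C)[C@H](C)C3)C6=C(CCCl)CC[C@H]16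
F3 | step 15 | C8–C9 cyclised ene-lactam iodide | COC(=O)C1C[C@@]2(C(=O)N3C=C[C@]2(CO[Si](C)(C)C(C)(C)C)CC[C@@H](O[Si](c4ccccc4)(c5ccccc5)C(C)(C)C)[C@H](C)C3)C6=C(CCI)CC[C@H]16
F4 | step 13 | N–H glutarimide from 16 | COC(=O)C(CC1C(=O)NC(=O)C[C@]1(CO[Si](C)(C)C(C)(C)C)CCC=C)[C@H]1CCC(CCCl)=C1I
F5 | step 13 | C2 aldehyde | COC(=O)C(CC1C(=O)NC(=O)C[C@]1(CO[Si](C)(C)C(C)(C)C)CCC=O)[C@H]1CCC(CCCl)=C1I
F6 | step 13 | Evans syn-aldol adduct (C2 R, C18 S in the adduct) | COC(=O)C(CC1C(=O)NC(=O)C[C@]1(CO[Si](C)(C)C(C)(C)C)CC[C@@H](O)[C@H](C)C(=O)N2[C@@H](Cc3ccccc3)COC2=O)[C@H]1CCC(CCCl)=C1I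
F7 | step 13 | C2 TBDPS ether of F6 | COC(=O)C(CC1C(=O)NC(=O)C[C@]1(CO[Si](C)(C)C(C)(C)C)CC[C@@H](O[Si](c2ccccc2)(c3ccccc3)C(C)(C)C)[C@H](C)C(=O)N4[C@@H](Cc5ccccc5)COC4=O)[C@H]1CCC(CCCl)=C1I
F8 | step 13 | C19 primary alcohol | COC(=O)C(CC1C(=O)NC(=O)C[C@]1(CO[Si](C)(C)C(C)(C)C)CC[C@@H](O[Si](c2ccccc2)(c3ccccc3)C(C)(C)C)[C@H](C)CO)[C@H]1CCC(CCCl)=C1I
F9 | step 10 | C7 α-hydroxy ketone | COC(=O)C(CC1C(=O)C(O)C[C@]1(CO[Si](C)(C)C(C)(C)C)CCC=C)[C@H]1CCC(CCCl)=C1I
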